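The route rests on cutting the decamethylene tether between its oxygen-bearing CH2 (the carbon esterified to C1 of the malate) and the next CH2. Both atoms are unbranched primary carbons, remote from the γ-lactone ring and from all three stereocentres, so each can be traced to a carboxyl group: a glycolate-type acyloxyacetic acid on the protected (R)-malate and an ω-carboxylic acid on the lactone diester. A nickel-electrocatalytic doubly decarboxylative coupling of the two N-hydroxyphthalimide esters forms this C(sp3)–C(sp3) bond and joins both halves in one operation. The lactone core, with its quaternary and tertiary stereocentres, comes from an organocatalytic Mukaiyama–Michael addition.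

Key step: step 12

Remark: the SMILES is read as (R)-malate, (S) at the chain C–H and (R) at the lactone quaternary carbon; 1, 5, 8, 13, 15 and the imidazolidinone catalyst are taken as catalogue items.

Step 1
Reactants: 1 tert-butyl furan-2-carboxylate
Product: 3 tert-butyl 5-oxo-2,5-dihydrofuran-2-carboxylate (racemic), via 5-boryl furoate 2 (not isolated)
Conditions: [Ir(OMe)(cod)]2 (1.5 mol%), 4,4′-di-tert-butyl-2,2′-bipyridine (3 mol%), B2pin2 (1.0 equiv), THF, rt; then Oxone, acetone/H2O, 0 °C
Reagents that add atoms: bis(pinacolato)diboron CC1(C)OB(OC1(C)C)B1OC(C)(C)C(C)(C)O1 (boron of 2 only); potassium peroxymonosulfate [K+].[O-]S(=O)(=O)OO (new oxygen of 3)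
Why: Iridium-catalysed C–H borylation of a 2-substituted furan should go to the free α-position C5, and ipso-oxidation of the boronate gives the 5-hydroxyfuran, which tautomerises to the butenolide (C–H borylation/oxidation sequence).

Step 2
Reactants: 3 tert-butyl 5-oxo-2,5-dihydrofuran-2-carboxylate
Product: 4 tert-butyl 5-[(trimethylsilyl)oxy]furan-2-carboxylate
Conditions: TMSOTf (1.2 equiv), Et3N (1.5 equiv), CH2Cl2, 0 °C; non-aqueous work-up, used directly
Reagents that add atoms: trimethylsilyl trifluoromethanesulfonate C[Si](C)(C)OS(=O)(=O)C(F)(F)F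
Why: Soft enolisation at the doubly activated C2–H and O-silylation of the lactone carbonyl should give the aromatic 2-silyloxyfuran (silyl dienol ether formation), and either double-bond tautomer of 3 converges on 4.

Step 3
Reactants: 4 tert-butyl 5-[(trimethylsilyl)oxy]furan-2-carboxylate; 5 tert-butyl (E)-4-oxobut-2-enoate
Product: 7 tert-butyl (2R)-2-[(2S)-1-tert-butoxy-1,4-dioxobutan-2-yl]-5-oxo-2,5-dihydrofuran-2-carboxylate, via iminium ion 6 (not isolated)
Conditions: (2R,5R)-5-benzyl-2-tert-butyl-3-methylimidazolidin-4-one (20 mol%), TfOH (20 mol%), H2O (2 equiv), CHCl3, −20 °C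
Reagents that add atoms: none
Why: Organocatalytic vinylogous Mukaiyama–Michael addition, in which the amine salt condenses with 5 to the E-iminium ion 6, its benzyl and tert-butyl groups leave one face of the β-carbon open to C5 of furan 4 so that the (S) C–H centre should be catalyst-controlled, and the (R) quaternary centre follows from the furan face presented in the open transition state, a preference that the small trimethylsilyl group and the strong-acid co-catalyst are chosen to steer toward the unlike (S,R) isomer.

Step 4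
Reactants: 7 tert-butyl (2R)-2-[(2S)-1-tert-butoxy-1,4-dioxobutan-2-yl]-5-oxo-2,5-dihydrofuran-2-carboxylate; 8 (7-carboxyheptyl)triphenylphosphonium bromide
Product: 10 (8Z,11S)-11-(tert-butoxycarbonyl)-11-[(2R)-2-(tert-butoxycarbonyl)-5-oxo-2,5-dihydrofuran-2-yl]undec-8-enoic acid, via phosphorus ylide 9 (not isolated)
Conditions: 8 (1.3 equiv), NaHMDS (2.5 equiv), THF, 0 °C; then 7, −78 → 0 °C; cold 1 M HCl work-up
Reagents that add atoms: none
Why: Wittig olefination with a non-stabilised carboxylate-bearing ylide should add to the aldehyde at −78 °C faster than it enolises it, with the base kept below two equivalents per salt so that no free amide remains, and the Z geometry is irrelevant because the alkene is reduced in step 5.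

Step 5
Reactants: 10 (8Z,11S)-11-(tert-butoxycarbonyl)-11-[(2R)-2-(tert-butoxycarbonyl)-5-oxo-2,5-dihydrofuran-2-yl]undec-8-enoic acid
Product: 11 (11S)-11-(tert-butoxycarbonyl)-11-[(2R)-2-(tert-butoxycarbonyl)-5-oxooxolan-2-yl]undecanoic acid
Conditions: H2 (1 atm), 10% Pd/C, EtOAc, rt
Reagents that add atoms: none
Why: Heterogeneous catalytic hydrogenation should saturate both the chain alkene and the butenolide C=C without touching the tert-butyl esters, the lactone or either stereocentre, and creates no new stereocentre.

Step 6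
Reactants: 11 (11S)-11-(tert-butoxycarbonyl)-11-[(2R)-2-(tert-butoxycarbonyl)-5-oxooxolan-2-yl]undecanoic acid
Product: 12 1,3-dioxoisoindolin-2-yl (11S)-11-(tert-butoxycarbonyl)-11-[(2R)-2-(tert-butoxycarbonyl)-5-oxooxolan-2-yl]undecanoate
Conditions: N-hydroxyphthalimide (1.1 equiv), DIC (1.1 equiv), DMAP (10 mol%), CH2Cl2, rt
Reagents that add atoms: N-hydroxyphthalimide O=C1c2ccccc2C(=O)N1O
Why: Carbodiimide-mediated esterification of the only free carboxylic acid should give the redox-active ester (Steglich-type active ester formation).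

Step 7
Reactants: 13 (2R)-2-amino-4-tert-butoxy-4-oxobutanoic acid (H-D-Asp(OtBu)-OH)
Product: 14 (2R)-4-tert-butoxy-2-hydroxy-4-oxobutanoic acid
Conditions: NaNO2 (2 equiv), AcOH/H2O (1:4), 0 °C → rt
Reagents that add atoms: water O
Why: Diazotisation of the α-amino acid and hydrolysis should proceed with net retention through double inversion with participation of the neighbouring carboxylate, so the (R) centre of the amino acid becomes the (R) carbinol, and the tert-butyl ester should survive the weakly acidic medium.

Step 8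
Reactants: 14 (2R)-4-tert-butoxy-2-hydroxy-4-oxobutanoic acid; 15 benzyl bromoacetate
Product: 16 1-[2-(benzyloxy)-2-oxoethyl] 4-tert-butyl (2R)-2-hydroxybutanedioate
Conditions: 15 (1.05 equiv), KHCO3 (1.1 equiv), DMF, rt
Reagents that add atoms: none
Why: SN2 O-alkylation of the carboxylate by the α-bromo ester should be fully chemoselective over the unionised secondary hydroxyl (carboxylate alkylation).

Step 9
Reactants: 16 1-[2-(benzyloxy)-2-oxoethyl] 4-tert-butyl (2R)-2-hydroxybutanedioate
Product: 17 1-[2-(benzyloxy)-2-oxoethyl] 4-tert-butyl (2R)-2-[(triethylsilyl)oxy]butanedioate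
Conditions: Et3SiCl (1.2 equiv), imidazole (2 equiv), CH2Cl2, 0 °C → rt
Reagents that add atoms: chlorotriethylsilane CC[Si](Cl)(CC)CC
Why: Imidazole-promoted silylation masks the hydroxyl, which would otherwise attack the activated glycolate carbonyl in steps 11 and 12, under conditions too mild for β-elimination or epimerisation (silyl ether formation).

Step 10
Reactants: 17 1-[2-(benzyloxy)-2-oxoethyl] 4-tert-butyl (2R)-2-[(triethylsilyl)oxy]butanedioate
Product: 18 {[(2R)-4-tert-butoxy-4-oxo-2-[(triethylsilyl)oxy]butanoyl]oxy}acetic acid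
Conditions: H2 (1 atm), 10% Pd/C, EtOAc, rt
Reagents that add atoms: none
Why: Hydrogenolysis cleaves only the benzyl ester, since the tert-butyl ester, the silyl ether (in a non-protic solvent) and the alkyl ester link are inert (benzyl ester hydrogenolysis).

Step 11
Reactants: 18 {[(2R)-4-tert-butoxy-4-oxo-2-[(triethylsilyl)oxy]butanoyl]oxy}acetic acid
Product: 19 4-tert-butyl 1-{2-[(1,3-dioxoisoindolin-2-yl)oxy]-2-oxoethyl} (2R)-2-[(triethylsilyl)oxy]butanedioate
Conditions: N-hydroxyphthalimide (1.1 equiv), DIC (1.1 equiv), DMAP (5 mol%), CH2Cl2, 0 °C → rt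
Reagents that add atoms: N-hydroxyphthalimide O=C1c2ccccc2C(=O)N1O
Why: Carbodiimide coupling of the single free acid should give the α-acyloxy redox-active ester, which is purified by rapid filtration and used at once (Steglich-type active ester formation).

Step 12
Reactants: 12 1,3-dioxoisoindolin-2-yl (11S)-11-(tert-butoxycarbonyl)-11-[(2R)-2-(tert-butoxycarbonyl)-5-oxooxolan-2-yl]undecanoate; 19 4-tert-butyl 1-{2-[(1,3-dioxoisoindolin-2-yl)oxy]-2-oxoethyl} (2R)-2-[(triethylsilyl)oxy]butanedioate
Product: 22 4-tert-butyl 1-{(11S)-11-(tert-butoxycarbonyl)-11-[(2R)-2-(tert-butoxycarbonyl)-5-oxooxolan-2-yl]undecyl} (2R)-2-[(triethylsilyl)oxy]butanedioate, via alkyl radical 20 (not isolated), via acyloxymethyl radical 21 (not isolated)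
Conditions: 12 (1 equiv), 19 (3 equiv), NiCl2·6H2O (20 mol%), 2,2′:6′,2″-terpyridine (20 mol%), AgNO3 (0.3 equiv), (+)Mg/(−)RVC, NMP, rt, constant current, undivided cell
Reagents that add atoms: none
Why: Cathodic, nickel-mediated single-electron reduction of both N-acyloxyphthalimides triggers loss of phthalimide anion and CO2 to give the primary alkyl radical 20 and the acyloxymethyl radical 21, which are captured in turn by the terpyridine–nickel catalyst, and reductive elimination from the dialkylnickel species forms the CH2–CH2 bond while the magnesium anode supplies the electrons. The closest known reaction type is the nickel-electrocatalytic doubly decarboxylative C(sp3)–C(sp3) cross-coupling of redox-active esters, which tolerates α-oxygenated partners. No ring is closed and no stereocentre is created, and the three existing stereocentres are not adjacent to either radical site, so they should be untouched. The step needs cross- over homo-coupling, which the threefold excess of the cheaper partner 19, its easier reduction as an α-oxygenated ester and the easy separation of its small symmetric dimer should secure. The tert-butyl esters, silyl ether, lactone and linking ester should be inert at the mild cathodic potential of the silver-modified carbon cathode.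

Step 13
Reactants: 22 4-tert-butyl 1-{(11S)-11-(tert-butoxycarbonyl)-11-[(2R)-2-(tert-butoxycarbonyl)-5-oxooxolan-2-yl]undecyl} (2R)-2-[(triethylsilyl)oxy]butanedioate
Product: 23 (3R)-4-{[(11S)-11-carboxy-11-[(2R)-2-carboxy-5-oxooxolan-2-yl]undecyl]oxy}-3-hydroxy-4-oxobutanoic acid (target)
Conditions: TFA/CH2Cl2 (1:1), H2O (5 equiv), 0 °C → rt
Reagents that add atoms: none
Why: Acidolysis should remove all three tert-butyl esters and the triethylsilyl ether in one operation, while the γ-lactone and the primary alkyl ester link, which cannot ionise, are stable to anhydrous-type acid (global acidic deprotection).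

Compound list
1 | tert-butyl furan-2-carboxylate | CC(C)(C)OC(=O)c1ccco1 | starting material
2 | tert-butyl 5-(4,4,5,5-tetramethyl-1,3,2-dioxaborolan-2-yl)furan-2-carboxylate | CC(C)(C)OC(=O)c1ccc(B2OC(C)(C)C(C)(C)O2)o1 | intermediate (not isolated)
3 | tert-butyl 5-oxo-2,5-dihydrofuran-2-carboxylate (racemic) | CC(C)(C)OC(=O)C1C=CC(=O)O1 | intermediate
4 | tert-butyl 5-[(trimethylsilyl)oxy]furan-2-carboxylate | CC(C)(C)OC(=O)c1ccc(O[Si](C)(C)C)o1 | intermediate
5 | tert-butyl (E)-4-oxobut-2-enoate | CC(C)(C)OC(=O)/C=C/C=O | starting material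
6 | iminium triflate of 5 with (2R,5R)-5-benzyl-2-tert-butyl-3-methylimidazolidin-4-one | CN1[C@H](C(C)(C)C)[N+](=C/C=C/C(=O)OC(C)(C)C)[C@H](Cc2ccccc2)C1=O.[O-]S(=O)(=O)C(F)(F)F | intermediate (not isolated)
7 | tert-butyl (2R)-2-[(2S)-1-tert-butoxy-1,4-dioxobutan-2-yl]-5-oxo-2,5-dihydrofuran-2-carboxylate | O=CC[C@H](C(=O)OC(C)(C)C)[C@@]1(C(=O)OC(C)(C)C)C=CC(=O)O1 | intermediate
8 | (7-carboxyheptyl)triphenylphosphonium bromide | OC(=O)CCCCCCC[P+](c1ccccc1)(c1ccccc1)c1ccccc1.[Br-] | starting material
9 | sodium 8-(triphenyl-λ5-phosphanylidene)octanoate | [Na+].[O-]C(=O)CCCCCCC=P(c1ccccc1)(c1ccccc1)c1ccccc1 | intermediate (not isolated)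
10 | (8Z,11S)-11-(tert-butoxycarbonyl)-11-[(2R)-2-(tert-butoxycarbonyl)-5-oxo-2,5-dihydrofuran-2-yl]undec-8-enoic acid | OC(=O)CCCCCC/C=C\C[C@H](C(=O)OC(C)(C)C)[C@@]1(C(=O)OC(C)(C)C)C=CC(=O)O1 | intermediate
11 | (11S)-11-(tert-butoxycarbonyl)-11-[(2R)-2-(tert-butoxycarbonyl)-5-oxooxolan-2-yl]undecanoic acid | OC(=O)CCCCCCCCC[C@H](C(=O)OC(C)(C)C)[C@@]1(C(=O)OC(C)(C)C)CCC(=O)O1 | intermediate
12 | 1,3-dioxoisoindolin-2-yl (11S)-11-(tert-butoxycarbonyl)-11-[(2R)-2-(tert-butoxycarbonyl)-5-oxooxolan-2-yl]undecanoate | O=C(ON1C(=O)c2ccccc2C1=O)CCCCCCCCC[C@H](C(=O)OC(C)(C)C)[C@@]3(C(=O)OC(C)(C)C)CCC(=O)O3 | intermediate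
13 | (2R)-2-amino-4-tert-butoxy-4-oxobutanoic acid (H-D-Asp(OtBu)-OH) | N[C@H](CC(=O)OC(C)(C)C)C(=O)O | starting material
14 | (2R)-4-tert-butoxy-2-hydroxy-4-oxobutanoic acid | O[C@H](CC(=O)OC(C)(C)C)C(=O)O | intermediate
15 | benzyl bromoacetate | BrCC(=O)OCc1ccccc1 | starting material
16 | 1-[2-(benzyloxy)-2-oxoethyl] 4-tert-butyl (2R)-2-hydroxybutanedioate | O[C@H](CC(=O)OC(C)(C)C)C(=O)OCC(=O)OCc1ccccc1 | intermediate
17 | 1-[2-(benzyloxy)-2-oxoethyl] 4-tert-butyl (2R)-2-[(triethylsilyl)oxy]butanedioate | CC[Si](CC)(CC)O[C@H](CC(=O)OC(C)(C)C)C(=O)OCC(=O)OCc1ccccc1 | intermediate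
18 | {[(2R)-4-tert-butoxy-4-oxo-2-[(triethylsilyl)oxy]butanoyl]oxy}acetic acid | CC[Si](CC)(CC)O[C@H](CC(=O)OC(C)(C)C)C(=O)OCC(=O)O | intermediate
19 | 4-tert-butyl 1-{2-[(1,3-dioxoisoindolin-2-yl)oxy]-2-oxoethyl} (2R)-2-[(triethylsilyl)oxy]butanedioate | CC[Si](CC)(CC)O[C@H](CC(=O)OC(C)(C)C)C(=O)OCC(=O)ON1C(=O)c2ccccc2C1=O | intermediate
20 | primary alkyl radical from 12 after loss of CO2 and phthalimide anion | [CH2]CCCCCCCC[C@H](C(=O)OC(C)(C)C)[C@@]1(C(=O)OC(C)(C)C)CCC(=O)O1 | intermediate (not isolated)
21 | acyloxymethyl radical from 19 after loss of CO2 and phthalimide anion | CC[Si](CC)(CC)O[C@H](CC(=O)OC(C)(C)C)C(=O)O[CH2] | intermediate (not isolated)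
22 | 4-tert-butyl 1-{(11S)-11-(tert-butoxycarbonyl)-11-[(2R)-2-(tert-butoxycarbonyl)-5-oxooxolan-2-yl]undecyl} (2R)-2-[(triethylsilyl)oxy]butanedioate | CC[Si](CC)(CC)O[C@H](CC(=O)OC(C)(C)C)C(=O)OCCCCCCCCCC[C@H](C(=O)OC(C)(C)C)[C@@]1(C(=O)OC(C)(C)C)CCC(=O)O1 | intermediate
23 | (3R)-4-{[(11S)-11-carboxy-11-[(2R)-2-carboxy-5-oxooxolan-2-yl]undecyl]oxy}-3-hydroxy-4-oxobutanoic acid | O=C(O)C[C@@H](O)C(=O)OCCCCCCCCCC[C@H](C(=O)O)[C@@]1(C(=O)O)CCC(=O)O1 | target

Total step count: 13. Longest linear sequence: 8 steps (steps 1–6, 12, 13).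

Steps most likely to fail

Step 12. The two radicals may pair without bias or be reduced and protonated at the cathode, so that homo-coupling and hydrodecarboxylation of the valuable partner outrun cross-coupling; the activated ester 19 may also be cleaved by the magnesium salts before it is reduced. The fallback forms the same CH2–CH2 bond by a redox-neutral, polarity-matched route. It sets out from acid 11, which would undergo silver-catalysed decarboxylative bromination (Ag(phen)2OTf cat., dibromoisocyanuric acid, DCE) to give tert-butyl (2R)-2-[(1S)-10-bromo-1-(tert-butoxycarbonyl)decyl]-5-oxooxolane-2-carboxylate F1. This bromide and the free α-acyloxy acid 18 would then be joined by iridium/nickel metallaphotoredox decarboxylative alkylation (Ir[dF(CF3)ppy]2(dtbbpy)PF6, NiCl2·glyme, 4,4′-dimethoxy-2,2′-bipyridine, Cs2CO3, MeCN/H2O, blue LEDs). Here the easily oxidised α-oxy carboxylate supplies the radical and the bromide enters by oxidative addition. The fallback comes back to the route at 22.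

Step 3. Facial selectivity at the furan may be poor or of the wrong sense, which would set the quaternary centre incorrectly, and the silyl dienol ether may be hydrolysed before C–C bond formation. The fallback sets out from butenolide 3 and enal 5 and uses a direct vinylogous Michael addition: a diarylprolinol silyl ether, in the enantiomer that exposes the same enal face, activates 5 as its iminium ion, and the free dienol of 3, generated with a weak base additive, adds through a closed, ion-paired transition state. This gives an independent handle on which furanone face reacts. It comes back to the route at 7 and makes no new compound (F0).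

Step 4. The basic ylide may enolise the aldehyde and trigger retro-Michael fragmentation, or open the lactone by elimination next to the ester, in competition with olefination. The fallback sets out from 7 and avoids base. Methylenation with Zn/CH2Br2/TiCl4 would give tert-butyl (2R)-2-[(2S)-1-tert-butoxy-1-oxopent-4-en-2-yl]-5-oxo-2,5-dihydrofuran-2-carboxylate F2. Cross-metathesis of F2 with non-8-enoic acid (second-generation ruthenium benzylidene catalyst, CH2Cl2, 40 °C) would give (8E,11S)-11-(tert-butoxycarbonyl)-11-[(2R)-2-(tert-butoxycarbonyl)-5-oxo-2,5-dihydrofuran-2-yl]undec-8-enoic acid F3, whose alkene geometry is immaterial. Hydrogenation as in step 5 then returns to the route at 11.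

Further compounds
F1 | step 12 | tert-butyl (2R)-2-[(1S)-10-bromo-1-(tert-butoxycarbonyl)decyl]-5-oxooxolane-2-carboxylate | BrCCCCCCCCC[C@H](C(=O)OC(C)(C)C)[C@@]1(C(=O)OC(C)(C)C)CCC(=O)O1
F0 | step 3 | none | none
F2 | step 4 | tert-butyl (2R)-2-[(2S)-1-tert-butoxy-1-oxopent-4-en-2-yl]-5-oxo-2,5-dihydrofuran-2-carboxylate | C=CC[C@H](C(=O)OC(C)(C)C)[C@@]1(C(=O)OC(C)(C)C)C=CC(=O)O1
F3 | step 4 | (8E,11S)-11-(tert-butoxycarbonyl)-11-[(2R)-2-(tert-butoxycarbonyl)-5-oxo-2,5-dihydrofuran-2-yl]undec-8-enoic acid | OC(=O)CCCCCC/C=C/C[C@H](C(=O)OC(C)(C)C)[C@@]1(C(=O)OC(C)(C)C)C=CC(=O)O1
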